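## Analysis of the target

Atoms are numbered as in germacranolides: C1–C10 form the carbocycle, C11–C13 the lactone carbons (C12 carbonyl, C13 exocyclic methylene), C14 is the methyl on C10 and C15 the hydroxymethyl on C4.

The ten-membered carbocycle is bridged by an ether oxygen between C3 and C10, so that O, C3, C2, C1 and C10 form a 3(2H)-furanone inside an 11-oxabicyclo[6.2.1] frame. It is also fused at C6/C7 to an α-methylene-γ-butyrolactone (C6–O–C12(=O)–C11(=C13H2)–C7). There are four stereocentres, 6S, 7S, 8R and 10R. H6 and H7 are trans on the lactone, and O6, C11 and O8 are all syn along the C6–C7–C8 chain. The quaternary C10 is separated from this triad by the C9 methylene.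

The sensitive groups are the methylene lactone and the crotonate (both add amines, thiols and hydride), the cross-conjugated furanone, and the allylic C15 alcohol. An oxy-anion at O8 can also translactonise onto C12.

The difficulties are threefold: closing a medium ring that holds a cis C4=C5 alkene (C3 and C6 on the same side) and a bridgehead C2=C3 bond; keeping the two secondary oxygens that flank C7 differentiated (O6 as lactone, O8 as crotonate); and carrying the acyl groups through the ring closure.

The strategy rests on one feature. The C1 ketone lies between the quaternary C10 and the enol ether C2=C3, so the furanone is the cycloisomer of an α′-hydroxy ynone C10(OH)–C1(=O)–C2≡C3. That alkyne, joined to the cis C4=C5 alkene, is a stiff enyne that holds C2 close to C1.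

## Retrosynthetic reasoning

**O–C3 bond of the furanone.** Target 32 is opened to the ten-membered hydroxy ynone 31. Forward, the C10 hydroxyl adds 5-endo-dig to C3 of the activated alkyne. Cutting here removes the bridgehead alkene from the ring-closure problem, and the strain of the cycloalkyne is released in the last step. The closure is run under neutral gold catalysis rather than with an amine, because an amine would add to the methylene lactone and the crotonate.

**Adjustment of 31.** Ynone 31 comes from the bis-silyl ynone 30 and this from the propargylic alcohol 29. Both C1 epimers of 29 give the same ketone, so the carbinol configuration needs no control.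

**C1–C2 bond (ring closure).** Enynol 29 is cut between the carbinol carbon and the alkyne, giving the iodoalkyne aldehyde 27. The ring is cut here because the aldehyde is non-enolisable (C10 is quaternary) and the alkyne terminus is the only nucleophilic site that can be generated next to two esters and a methylene lactone. The enyne also leaves only the C6–C10 segment free to rotate. Forward, a chromium acetylide must add to the aldehyde faster than to another molecule.

**Functional groups of 27.** The aldehyde is taken back to a primary triethylsilyl ether, the iodoalkyne to the trimethylsilyl alkyne, and the crotonate to alcohol 24, through 26 and 25. All three changes are non-basic and are placed late, so the aldehyde exists for one step only.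

**C8 carbinol.** Alcohol 24 comes from ketone 23 by reagent-controlled reduction, and 23 from the dithiane 22. C8 is thus carried as a masked acyl group.

**C7–C8 and C11–C13 bonds.** Dithiane 22 is traced through the Mannich base 20 to butenolide 12 and the lithiated form of dithiane 17. Conjugate addition anti to the C6 substituent sets the trans lactone, and trapping the enolate brings in C13 in the same operation. The bond is cut here because C10 can then come from the chiral pool with C8 as its nucleophilic neighbour.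

**C6–C7 bond and lactone.** Butenolide 12 comes from the γ-hydroxy ynoate 10, which is made by asymmetric alkynylation of enynal 7 with methyl propiolate 8. This sets C6 by catalyst control and delivers C7, C11 and C12 at the right oxidation level.

**C3–C4 bond and the alkene.** Enynal 7 goes back through 6 to the Z-iodoalkene 4 and trimethylsilylacetylene 5. Iodide 4 arises from but-2-yne-1,4-diol 1 via 2 by directed trans-hydroalumination, which fixes the C4=C5 geometry at the start.

**C8–C9 bond.** Dithiane 17 comes via diol 16 from 1,3-dithiane 14 and (S)-2-methylglycidol 13. The epoxide is opened at its CH2 carbon, so C10 is never touched.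

## Alternatives that were turned down

**Alternative 1:** The ring is cut at C7–C8 with the furanone already in place. Forward, SmI2 reduces the C8 aldehyde of the furanone butenolide A1 to a ketyl that adds to the butenolide β-carbon C7, giving the hydroxy lactone A2.
- For: ring, C7 and C8 are made in one step, no strained alkyne is needed, and attack anti to the C6 substituent would give the trans lactone.
- Against: the cross-conjugated furanone of A1 is itself reducible by SmI2. The C8 configuration depends on a transannular transition state with no clear control element. The samarium alkoxide at O8 can translactonise onto C12. A2 also lacks C13 and the crotonate, so a strong-base methylenation would have to be run on the furanone.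
- Comparison: it is stronger in bonds and stereocentres per step. The chosen route instead sets all four centres before ring closure and needs only three mild steps after it.

**Alternative 2:** The C10–O bond (and the C1–O bond) is cut. Forward, m-CPBA epoxidises the C1=C10 alkene of the ten-membered dienone A3, and camphorsulfonic acid lets the C3 carbonyl oxygen attack C10 with loss of a C2 proton, giving the dihydrofuranol A4.
- For: it follows the likely biogenesis, the acyl groups are already in place, and only an allylic oxidation remains.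
- Against: it does not say how the ten-membered ring of A3 is made, so the hardest problem is moved rather than solved. C10 would be set by face selectivity on a flexible germacradiene and by an SN1-like opening at a tertiary carbon. Protonated germacrene epoxides also cyclise transannularly through carbon.
- Comparison: its end game is as short or shorter. The chosen route takes C10 from the chiral pool and makes the ring-forming step itself the plan.

**Alternative 3:** C3–C4, C2–C3 and O–C3 are cut, with CO supplying C3. Forward, the iodoalkene propargylic alcohol A5 undergoes a ring-closing carbonylative Sonogashira coupling (CO, PdCl2(PPh3)2, Et3N); Et2NH then closes the furanone to give A6.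
- For: it is the most convergent plan, with three bonds and both rings formed in one pot, no iodoalkyne and no separate oxidation.
- Against: the acylpalladium–acetylide coupling to a strained ten-membered ynone must outrun the direct coupling and oligomerisation. The amine step forbids the methylene lactone and the crotonate, so A6 lacks both and at least four further steps (strong-base methylenation, desilylation, acylation) follow on the furanone.
- Comparison: it is stronger in bonds per step. The chosen route offers an amine-free end game with every acyl group already present, and a ring closure of a type known for ten-membered rings that hold an enyne.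

Key step: step 16

Remark: CIP descriptors are given per compound because priorities change along the route. The C4=C5 alkene keeps one geometry throughout (C3 and C6 cis); it is E by the sequence rules while C3 is an alkyne carbon and Z in the furanone.
Assumption: [(2S)-2-methyloxiran-2-yl]methanol 13 is bought as the single enantiomer; otherwise it is one asymmetric epoxidation away from 2-methylprop-2-en-1-ol.
Abbreviations: TBS = tert-butyl(dimethyl)silyl, TES = triethylsilyl, TMS = trimethylsilyl.

## Route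

Step 1
Reactants: 1 but-2-yne-1,4-diol
Product: 2 4-(TBS-oxy)but-2-yn-1-ol
Conditions: NaH (1.0 equiv), THF, 0 °C; TBSCl (1.0 equiv), 0 °C to rt
Reagents that add atoms: tert-butyl(chloro)dimethylsilane, CC(C)(C)[Si](C)(C)Cl
Why: Monosilylation of a symmetrical diol through its poorly soluble monosodium alkoxide, which should limit bis-silylation; unreacted diol is washed out with water.

Step 2
Reactants: 2 4-(TBS-oxy)but-2-yn-1-ol
Product: 4 (2Z)-4-(TBS-oxy)-3-iodobut-2-en-1-ol, via cyclic alkenylaluminate 3 (not isolated)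
Conditions: NaAlH2(OCH2CH2OCH3)2 (Red-Al, 1.5 equiv), THF, 0 °C to rt; EtOAc; I2 (2 equiv), −78 to 0 °C
Reagents that add atoms: iodine, II
Why: Hydroxyl-directed trans-hydroalumination puts hydride on C5 and aluminium on C4; iodinolysis with retention should give the alkenyl iodide with iodine cis to the carbinol carbon C6, which fixes the C4=C5 geometry.

Step 3
Reactants: 4 (2Z)-4-(TBS-oxy)-3-iodobut-2-en-1-ol; 5 ethynyl(trimethyl)silane
Product: 6 (2E)-3-[(TBS-oxy)methyl]-5-TMS-pent-2-en-4-yn-1-ol
Conditions: PdCl2(PPh3)2 (3 mol%), CuI (6 mol%), Et3N, THF, rt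
Reagents that add atoms: none
Why: Sonogashira coupling of an alkenyl iodide goes with retention of geometry and tolerates the free alcohol, so C3 and C2 are attached cis to C6.

Step 4
Reactants: 6 (2E)-3-[(TBS-oxy)methyl]-5-TMS-pent-2-en-4-yn-1-ol
Product: 7 (2E)-3-[(TBS-oxy)methyl]-5-TMS-pent-2-en-4-ynal
Conditions: MnO2 (excess), CH2Cl2, rt
Reagents that add atoms: none
Why: Allylic oxidation with MnO2 stops at the aldehyde; the formyl group already sits cis to the small alkynyl group, so no geometric isomerisation is expected.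

Step 5
Reactants: 7 (2E)-3-[(TBS-oxy)methyl]-5-TMS-pent-2-en-4-ynal; 8 methyl prop-2-ynoate
Product: 10 methyl (4S,5E)-6-[(TBS-oxy)methyl]-4-hydroxy-8-TMS-oct-5-ene-2,7-diynoate, via methylzinc acetylide 9 (not isolated)
Conditions: 8 (2.8 equiv), Me2Zn (2.9 equiv), (R,R)-ProPhenol (20 mol%), Ph3P=O (40 mol%), toluene, 0 °C; then 7, 0 to 4 °C
Reagents that add atoms: none
Why: Catalytic asymmetric alkynylation by a dinuclear zinc–ProPhenol complex; the acetylide must add to the Re face of the enal to set C6 (4S in 10). The ligand antipode is the one that corresponds to this face, and the assignment would be checked by Mosher analysis on the first run.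

Step 6
Reactants: 10 methyl (4S,5E)-6-[(TBS-oxy)methyl]-4-hydroxy-8-TMS-oct-5-ene-2,7-diynoate
Product: 12 (5R)-5-{(1E)-2-[(TBS-oxy)methyl]-4-TMS-but-1-en-3-yn-1-yl}furan-2(5H)-one, via (Z)-hydroxy enoate 11 (not isolated)
Conditions: H2 (1 atm), Pd/CaCO3 poisoned with Pb(OAc)2, quinoline, EtOAc, rt, stopped after 1 equiv H2; then PPTS (cat.), CH2Cl2, rt
Reagents that add atoms: none
Why: Lindlar cis-semihydrogenation should take the unhindered, electron-poor ynoate before the silyl-capped conjugated alkyne; the Z-γ-hydroxy enoate then lactonises to the butenolide without touching C6.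

Step 7
Reactants: 13 [(2S)-2-methyloxiran-2-yl]methanol; 14 1,3-dithiane
Product: 16 (2R)-3-(1,3-dithian-2-yl)-2-methylpropane-1,2-diol, via 2-lithio-1,3-dithiane 15 (not isolated)
Conditions: 14 (2.3 equiv), n-BuLi (2.2 equiv), THF, −30 °C; then 13, DMPU, −30 °C to rt
Reagents that add atoms: none
Why: Epoxide opening by a dithiane anion at the unsubstituted epoxide carbon (C9), after the first equivalent has deprotonated the hydroxyl; no bond to the quaternary C10 is broken, so its configuration comes unchanged from 13.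

Step 8
Reactants: 16 (2R)-3-(1,3-dithian-2-yl)-2-methylpropane-1,2-diol
Product: 17 2-[(2R)-2-methyl-2,3-bis(TES-oxy)propyl]-1,3-dithiane
Conditions: TESOTf (2.5 equiv), 2,6-lutidine (4 equiv), CH2Cl2, −78 to 0 °C
Reagents that add atoms: triethylsilyl trifluoromethanesulfonate, CC[Si](CC)(CC)OS(=O)(=O)C(F)(F)F
Why: Silyl triflate silylation covers both the primary (C1) and the hindered tertiary (C10) hydroxyl in one operation.

Step 9
Reactants: 17 2-[(2R)-2-methyl-2,3-bis(TES-oxy)propyl]-1,3-dithiane; 12 (5R)-5-{(1E)-2-[(TBS-oxy)methyl]-4-TMS-but-1-en-3-yn-1-yl}furan-2(5H)-one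
Product: 20 (3S,4R,5S)-3-[(dimethylamino)methyl]-4-{2-[(2R)-2-methyl-2,3-bis(TES-oxy)propyl]-1,3-dithian-2-yl}-5-{(1E)-2-[(TBS-oxy)methyl]-4-TMS-but-1-en-3-yn-1-yl}oxolan-2-one, via lithiated dithiane 18 (not isolated), via lithium lactone enolate 19 (not isolated)
Conditions: 17 (1.2 equiv), t-BuLi (1.2 equiv), THF/HMPA 10:1, −78 °C; 12, −78 °C; CH2=NMe2+ I− (3 equiv), −78 to 0 °C
Reagents that add atoms: N,N-dimethylmethyleneiminium iodide (Eschenmoser's salt), C=[N+](C)C.[I-]
Why: Conjugate addition of a 2-lithio-1,3-dithiane (acyl anion equivalent for C8) to a butenolide, steered to the β-carbon by HMPA; attack at C7 anti to the C6 side chain should give the trans lactone. The enolate is trapped in a Mannich reaction that brings in C13; the C11 centre (expected trans to C7) disappears in step 10.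

Step 10
Reactants: 20 (3S,4R,5S)-3-[(dimethylamino)methyl]-4-{2-[(2R)-2-methyl-2,3-bis(TES-oxy)propyl]-1,3-dithian-2-yl}-5-{(1E)-2-[(TBS-oxy)methyl]-4-TMS-but-1-en-3-yn-1-yl}oxolan-2-one
Product: 22 (4R,5S)-3-methylidene-4-{2-[(2R)-2-methyl-2,3-bis(TES-oxy)propyl]-1,3-dithian-2-yl}-5-{(1E)-2-[(TBS-oxy)methyl]-4-TMS-but-1-en-3-yn-1-yl}oxolan-2-one, via ammonium iodide 21 (not isolated)
Conditions: MeI (3 equiv), MeOH/CH2Cl2, rt; then aq. NaHCO3, rt
Reagents that add atoms: none
Why: Quaternisation and E1cB loss of trimethylamine unveil the methylene lactone under mild base while C8 is still masked; the amine is far more nucleophilic towards MeI than the dithiane sulfur.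

Step 11
Reactants: 22 (4R,5S)-3-methylidene-4-{2-[(2R)-2-methyl-2,3-bis(TES-oxy)propyl]-1,3-dithian-2-yl}-5-{(1E)-2-[(TBS-oxy)methyl]-4-TMS-but-1-en-3-yn-1-yl}oxolan-2-one
Product: 23 (4R,5S)-3-methylidene-4-[(3R)-3-methyl-3,4-bis(TES-oxy)butanoyl]-5-{(1E)-2-[(TBS-oxy)methyl]-4-TMS-but-1-en-3-yn-1-yl}oxolan-2-one
Conditions: Dess–Martin periodinane (3 equiv), MeCN/CH2Cl2/H2O 8:1:1, rt
Reagents that add atoms: water, O
Why: Oxidative dethioacetalisation by a hypervalent iodine reagent under near-neutral conditions should spare the silyl ethers, the silyl alkyne and the methylene lactone; no base is present, so the acidic C7 hydrogen next to the new ketone is left alone.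

Step 12
Reactants: 23 (4R,5S)-3-methylidene-4-[(3R)-3-methyl-3,4-bis(TES-oxy)butanoyl]-5-{(1E)-2-[(TBS-oxy)methyl]-4-TMS-but-1-en-3-yn-1-yl}oxolan-2-one
Product: 24 (4S,5S)-4-[(1R,3R)-1-hydroxy-3-methyl-3,4-bis(TES-oxy)butyl]-3-methylidene-5-{(1E)-2-[(TBS-oxy)methyl]-4-TMS-but-1-en-3-yn-1-yl}oxolan-2-one
Conditions: (S)-2-methyl-CBS-oxazaborolidine (1.0 equiv), catecholborane (2 equiv), toluene/CH2Cl2, −78 °C
Reagents that add atoms: none
Why: Corey–Bakshi–Shibata reduction; with the branched ring carbon C7 as the large group and the C9 methylene as the small one, the (S)-catalyst should deliver hydride to the Si face and give the 8R carbinol by reagent control. Catecholborane at −78 °C should leave the methylene lactone alone.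

Step 13
Reactants: 24 (4S,5S)-4-[(1R,3R)-1-hydroxy-3-methyl-3,4-bis(TES-oxy)butyl]-3-methylidene-5-{(1E)-2-[(TBS-oxy)methyl]-4-TMS-but-1-en-3-yn-1-yl}oxolan-2-one
Product: 25 (1R,3R)-3-methyl-1-[(2S,3S)-4-methylidene-5-oxo-2-{(1E)-2-[(TBS-oxy)methyl]-4-TMS-but-1-en-3-yn-1-yl}oxolan-3-yl]-3,4-bis(TES-oxy)butyl (2E)-but-2-enoate
Conditions: (E)-crotonic anhydride (2 equiv), DMAP (0.2 equiv), pyridine, CH2Cl2, 0 °C to rt
Reagents that add atoms: (2E)-but-2-enoic anhydride, C/C=C/C(=O)OC(=O)/C=C/C
Why: DMAP-catalysed acylation of the secondary alcohol with retention at C8; the weakly basic conditions should avoid translactonisation onto O8 and deconjugation of the crotonate.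

Step 14
Reactants: 25 (1R,3R)-3-methyl-1-[(2S,3S)-4-methylidene-5-oxo-2-{(1E)-2-[(TBS-oxy)methyl]-4-TMS-but-1-en-3-yn-1-yl}oxolan-3-yl]-3,4-bis(TES-oxy)butyl (2E)-but-2-enoate
Product: 26 (1R,3R)-1-[(2S,3S)-2-{(1E)-2-[(TBS-oxy)methyl]-4-iodobut-1-en-3-yn-1-yl}-4-methylidene-5-oxooxolan-3-yl]-3-methyl-3,4-bis(TES-oxy)butyl (2E)-but-2-enoate
Conditions: N-iodosuccinimide (1.3 equiv), AgNO3 (0.1 equiv), acetone, rt, dark
Reagents that add atoms: N-iodosuccinimide, O=C1CCC(=O)N1I
Why: Silver-catalysed iododesilylation of a trimethylsilyl alkyne through the silver acetylide gives the 1-iodoalkyne directly, with no basic step and no free terminal alkyne.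

Step 15
Reactants: 26 (1R,3R)-1-[(2S,3S)-2-{(1E)-2-[(TBS-oxy)methyl]-4-iodobut-1-en-3-yn-1-yl}-4-methylidene-5-oxooxolan-3-yl]-3-methyl-3,4-bis(TES-oxy)butyl (2E)-but-2-enoate
Product: 27 (1R,3R)-1-[(2S,3S)-2-{(1E)-2-[(TBS-oxy)methyl]-4-iodobut-1-en-3-yn-1-yl}-4-methylidene-5-oxooxolan-3-yl]-3-methyl-4-oxo-3-(TES-oxy)butyl (2E)-but-2-enoate
Conditions: (COCl)2 (4 equiv), DMSO (8 equiv), CH2Cl2, −78 to −40 °C; Et3N (12 equiv), −78 to 0 °C
Reagents that add atoms: none
Why: Under Swern conditions a primary triethylsilyl ether is cleaved in situ and oxidised to the aldehyde, while the tertiary triethylsilyl ether and the primary TBS ether are inert. The aldehyde has no α-hydrogen and is used at once.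

Step 16
Reactants: 27 (1R,3R)-1-[(2S,3S)-2-{(1E)-2-[(TBS-oxy)methyl]-4-iodobut-1-en-3-yn-1-yl}-4-methylidene-5-oxooxolan-3-yl]-3-methyl-4-oxo-3-(TES-oxy)butyl (2E)-but-2-enoate
Product: 29 (4E,6S,7S,8R,10R)-8-[(2E)-but-2-enoyloxy]-1-hydroxy-15-(TBS-oxy)-10-(TES-oxy)germacra-4,11(13)-dien-2-yn-12,6-olide (both C1 epimers), via alkynylchromium dichloride 28 (not isolated)
Conditions: CrCl2 (8 equiv), NiCl2 (1 mol% of the CrCl2), degassed THF, rt, 27 added over 10 h to a final 0.003 M
Reagents that add atoms: none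
Why: Divalent chromium reduces NiCl2 to zerovalent nickel, which inserts into the C2–I bond; transmetalation to trivalent chromium gives 28, which adds to the C1 aldehyde through a chromium-bound carbonyl and forms the C1–C2 bond. The closest known reaction type is the intramolecular Nozaki–Hiyama–Kishi coupling of 1-iodoalkynes with aldehydes that closes nine- and ten-membered enediyne rings. The ten-membered carbocycle closes in the 10-exo-trig mode, with the carbonyl oxygen outside the ring. The new C1 carbinol centre is under no control and needs none, since both epimers give ynone 30 in step 17. The step needs selectivity for the aldehyde over lactone, methylene lactone and crotonate, which the weakly basic, carbonyl-selective organochromium reagent should provide. It also needs ring closure over oligomerisation, which is served by slow addition at high dilution, by the non-enolisable aldehyde on quaternary C10, and by the stiff enyne (C3 cis to C6) that leaves only the C6–C10 segment free to rotate.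

Step 17
Reactants: 29 (4E,6S,7S,8R,10R)-8-[(2E)-but-2-enoyloxy]-1-hydroxy-15-(TBS-oxy)-10-(TES-oxy)germacra-4,11(13)-dien-2-yn-12,6-olide
Product: 30 (4E,6S,7S,8R,10R)-8-[(2E)-but-2-enoyloxy]-1-oxo-15-(TBS-oxy)-10-(TES-oxy)germacra-4,11(13)-dien-2-yn-12,6-olide
Conditions: Dess–Martin periodinane (1.5 equiv), NaHCO3, CH2Cl2, 0 °C to rt
Reagents that add atoms: none
Why: Dess–Martin oxidation of the propargylic alcohol gives the ynone under buffered, non-nucleophilic conditions; the two C1 epimers converge.

Step 18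
Reactants: 30 (4E,6S,7S,8R,10R)-8-[(2E)-but-2-enoyloxy]-1-oxo-15-(TBS-oxy)-10-(TES-oxy)germacra-4,11(13)-dien-2-yn-12,6-olide
Product: 31 (4E,6S,7S,8R,10R)-8-[(2E)-but-2-enoyloxy]-10,15-dihydroxy-1-oxogermacra-4,11(13)-dien-2-yn-12,6-olide
Conditions: HF·pyridine, pyridine, THF, 0 °C to rt
Reagents that add atoms: none
Why: Buffered HF·pyridine cleaves the primary TBS and the tertiary TES ether without touching the esters or the lactone; if the freed C10 hydroxyl already begins to add to the ynone, this only anticipates step 19.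

Step 19
Reactants: 31 (4E,6S,7S,8R,10R)-8-[(2E)-but-2-enoyloxy]-10,15-dihydroxy-1-oxogermacra-4,11(13)-dien-2-yn-12,6-olide
Product: 32 (4Z,6S,7S,8R,10R)-8-[(2E)-but-2-enoyloxy]-3,10-epoxy-15-hydroxy-1-oxogermacra-2,4,11(13)-trien-12,6-olide (CNP0225232.1)
Conditions: Ph3PAuCl (5 mol%), AgOTf (5 mol%), toluene, rt
Reagents that add atoms: none
Why: Gold-catalysed cycloisomerisation of an α′-hydroxy ynone to a 3(2H)-furanone: cationic monovalent gold activates the alkyne for 5-endo-dig attack of the C10 hydroxyl at C3, and protodeauration follows. Release of the cycloalkyne strain drives it, and the neutral conditions should leave methylene lactone, crotonate and the C15 alcohol untouched.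

## Compound list

1 | but-2-yne-1,4-diol | OCC#CCO | starting material
2 | 4-(TBS-oxy)but-2-yn-1-ol | OCC#CCO[Si](C)(C)C(C)(C)C | intermediate
3 | sodium cyclic alkenylaluminate (Al on C4 and on the C6 oxygen, two 2-methoxyethoxy ligands) | COCCO[Al-]1(OCCOC)OCC=C1CO[Si](C)(C)C(C)(C)C.[Na+] | intermediate
4 | (2Z)-4-(TBS-oxy)-3-iodobut-2-en-1-ol | OC/C=C(/CO[Si](C)(C)C(C)(C)C)I | intermediate
5 | ethynyl(trimethyl)silane | C#C[Si](C)(C)C | starting material
6 | (2E)-3-[(TBS-oxy)methyl]-5-TMS-pent-2-en-4-yn-1-ol | OC/C=C(/CO[Si](C)(C)C(C)(C)C)C#C[Si](C)(C)C | intermediate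
7 | (2E)-3-[(TBS-oxy)methyl]-5-TMS-pent-2-en-4-ynal | O=C/C=C(/CO[Si](C)(C)C(C)(C)C)C#C[Si](C)(C)C | intermediate
8 | methyl prop-2-ynoate | C#CC(=O)OC | starting material
9 | methyl 3-(methylzincio)prop-2-ynoate | C[Zn]C#CC(=O)OC | intermediate
10 | methyl (4S,5E)-6-[(TBS-oxy)methyl]-4-hydroxy-8-TMS-oct-5-ene-2,7-diynoate | COC(=O)C#C[C@@H](O)/C=C(/CO[Si](C)(C)C(C)(C)C)C#C[Si](C)(C)C | intermediate
11 | methyl (2Z,4R,5E)-6-[(TBS-oxy)methyl]-4-hydroxy-8-TMS-octa-2,5-dien-7-ynoate | COC(=O)/C=C\[C@@H](O)/C=C(/CO[Si](C)(C)C(C)(C)C)C#C[Si](C)(C)C | intermediate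
12 | (5R)-5-{(1E)-2-[(TBS-oxy)methyl]-4-TMS-but-1-en-3-yn-1-yl}furan-2(5H)-one | O=C1C=C[C@H](/C=C(/CO[Si](C)(C)C(C)(C)C)C#C[Si](C)(C)C)O1 | intermediate
13 | [(2S)-2-methyloxiran-2-yl]methanol | C[C@]1(CO)CO1 | starting material
14 | 1,3-dithiane | C1CSCSC1 | starting material
15 | 2-lithio-1,3-dithiane | [Li]C1SCCCS1 | intermediate
16 | (2R)-3-(1,3-dithian-2-yl)-2-methylpropane-1,2-diol | S1CCCSC1C[C@@](C)(O)CO | intermediate
17 | 2-[(2R)-2-methyl-2,3-bis(TES-oxy)propyl]-1,3-dithiane | S1CCCSC1C[C@@](C)(O[Si](CC)(CC)CC)CO[Si](CC)(CC)CC | intermediate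
18 | 2-lithio-2-[(2R)-2-methyl-2,3-bis(TES-oxy)propyl]-1,3-dithiane | [Li]C1(C[C@@](C)(O[Si](CC)(CC)CC)CO[Si](CC)(CC)CC)SCCCS1 | intermediate
19 | lithium enolate of the trans conjugate adduct (C12 enolate, C11 unsubstituted) | C1=C(O[Li])O[C@@H](/C=C(/CO[Si](C)(C)C(C)(C)C)C#C[Si](C)(C)C)[C@@H]1C2(C[C@@](C)(O[Si](CC)(CC)CC)CO[Si](CC)(CC)CC)SCCCS2 | intermediate
20 | (3S,4R,5S)-3-[(dimethylamino)methyl]-4-{2-[(2R)-2-methyl-2,3-bis(TES-oxy)propyl]-1,3-dithian-2-yl}-5-{(1E)-2-[(TBS-oxy)methyl]-4-TMS-but-1-en-3-yn-1-yl}oxolan-2-one | CN(C)C[C@H]1C(=O)O[C@@H](/C=C(/CO[Si](C)(C)C(C)(C)C)C#C[Si](C)(C)C)[C@@H]1C2(C[C@@](C)(O[Si](CC)(CC)CC)CO[Si](CC)(CC)CC)SCCCS2 | intermediate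
21 | trimethylammonium iodide of 20 | C[N+](C)(C)C[C@H]1C(=O)O[C@@H](/C=C(/CO[Si](C)(C)C(C)(C)C)C#C[Si](C)(C)C)[C@@H]1C2(C[C@@](C)(O[Si](CC)(CC)CC)CO[Si](CC)(CC)CC)SCCCS2.[I-] | intermediate
22 | (4R,5S)-3-methylidene-4-{2-[(2R)-2-methyl-2,3-bis(TES-oxy)propyl]-1,3-dithian-2-yl}-5-{(1E)-2-[(TBS-oxy)methyl]-4-TMS-but-1-en-3-yn-1-yl}oxolan-2-one | C=C1C(=O)O[C@@H](/C=C(/CO[Si](C)(C)C(C)(C)C)C#C[Si](C)(C)C)[C@@H]1C2(C[C@@](C)(O[Si](CC)(CC)CC)CO[Si](CC)(CC)CC)SCCCS2 | intermediate
23 | (4R,5S)-3-methylidene-4-[(3R)-3-methyl-3,4-bis(TES-oxy)butanoyl]-5-{(1E)-2-[(TBS-oxy)methyl]-4-TMS-but-1-en-3-yn-1-yl}oxolan-2-one | C=C1C(=O)O[C@@H](/C=C(/CO[Si](C)(C)C(C)(C)C)C#C[Si](C)(C)C)[C@@H]1C(=O)C[C@@](C)(O[Si](CC)(CC)CC)CO[Si](CC)(CC)CC | intermediate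
24 | (4S,5S)-4-[(1R,3R)-1-hydroxy-3-methyl-3,4-bis(TES-oxy)butyl]-3-methylidene-5-{(1E)-2-[(TBS-oxy)methyl]-4-TMS-but-1-en-3-yn-1-yl}oxolan-2-one | C=C1C(=O)O[C@@H](/C=C(/CO[Si](C)(C)C(C)(C)C)C#C[Si](C)(C)C)[C@@H]1[C@H](O)C[C@@](C)(O[Si](CC)(CC)CC)CO[Si](CC)(CC)CC | intermediate
25 | (1R,3R)-3-methyl-1-[(2S,3S)-4-methylidene-5-oxo-2-{(1E)-2-[(TBS-oxy)methyl]-4-TMS-but-1-en-3-yn-1-yl}oxolan-3-yl]-3,4-bis(TES-oxy)butyl (2E)-but-2-enoate | C=C1C(=O)O[C@@H](/C=C(/CO[Si](C)(C)C(C)(C)C)C#C[Si](C)(C)C)[C@@H]1[C@H](OC(=O)/C=C/C)C[C@@](C)(O[Si](CC)(CC)CC)CO[Si](CC)(CC)CC | intermediate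
26 | (1R,3R)-1-[(2S,3S)-2-{(1E)-2-[(TBS-oxy)methyl]-4-iodobut-1-en-3-yn-1-yl}-4-methylidene-5-oxooxolan-3-yl]-3-methyl-3,4-bis(TES-oxy)butyl (2E)-but-2-enoate | C=C1C(=O)O[C@@H](/C=C(/CO[Si](C)(C)C(C)(C)C)C#CI)[C@@H]1[C@H](OC(=O)/C=C/C)C[C@@](C)(O[Si](CC)(CC)CC)CO[Si](CC)(CC)CC | intermediate
27 | (1R,3R)-1-[(2S,3S)-2-{(1E)-2-[(TBS-oxy)methyl]-4-iodobut-1-en-3-yn-1-yl}-4-methylidene-5-oxooxolan-3-yl]-3-methyl-4-oxo-3-(TES-oxy)butyl (2E)-but-2-enoate | C=C1C(=O)O[C@@H](/C=C(/CO[Si](C)(C)C(C)(C)C)C#CI)[C@@H]1[C@H](OC(=O)/C=C/C)C[C@@](C)(O[Si](CC)(CC)CC)C=O | intermediate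
28 | alkynylchromium dichloride from 27 (CrCl2 on C2) | C=C1C(=O)O[C@@H](/C=C(/CO[Si](C)(C)C(C)(C)C)C#C[Cr](Cl)Cl)[C@@H]1[C@H](OC(=O)/C=C/C)C[C@@](C)(O[Si](CC)(CC)CC)C=O | intermediate
29 | (4E,6S,7S,8R,10R)-8-[(2E)-but-2-enoyloxy]-1-hydroxy-15-(TBS-oxy)-10-(TES-oxy)germacra-4,11(13)-dien-2-yn-12,6-olide (both C1 epimers) | C=C1C(=O)O[C@H]2/C=C(/CO[Si](C)(C)C(C)(C)C)C#CC(O)[C@@](C)(C[C@@H](OC(=O)/C=C/C)[C@H]12)O[Si](CC)(CC)CC | intermediate
30 | (4E,6S,7S,8R,10R)-8-[(2E)-but-2-enoyloxy]-1-oxo-15-(TBS-oxy)-10-(TES-oxy)germacra-4,11(13)-dien-2-yn-12,6-olide | C=C1C(=O)O[C@H]2/C=C(/CO[Si](C)(C)C(C)(C)C)C#CC(=O)[C@@](C)(C[C@@H](OC(=O)/C=C/C)[C@H]12)O[Si](CC)(CC)CC | intermediate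
31 | (4E,6S,7S,8R,10R)-8-[(2E)-but-2-enoyloxy]-10,15-dihydroxy-1-oxogermacra-4,11(13)-dien-2-yn-12,6-olide | C=C1C(=O)O[C@H]2/C=C(/CO)C#CC(=O)[C@@](C)(C[C@@H](OC(=O)/C=C/C)[C@H]12)O | intermediate
32 | (4Z,6S,7S,8R,10R)-8-[(2E)-but-2-enoyloxy]-3,10-epoxy-15-hydroxy-1-oxogermacra-2,4,11(13)-trien-12,6-olide (CNP0225232.1) | C=C1C(=O)O[C@H]2/C=C(/CO)C3=CC(=O)[C@@](C)(C[C@@H](OC(=O)/C=C/C)[C@H]12)O3 | target

## Step count and least certain steps

Total: 19 steps. Longest linear sequence: 17 steps (from 1 through steps 1–6 and 9–19); the dithiane branch (steps 7 and 8) joins at step 9.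

**Step 16 (key step).** The most likely failures are reduction without coupling (protonation of 28 to the terminal alkyne, or single-electron reduction of the methylene lactone by the excess divalent chromium) and intermolecular coupling, because the bent ten-membered enyne is strained. The fallback sets out from 25 and comes back at 29. The silyl alkyne is protodesilylated (AgNO3 cat., acetone/H2O) to the terminal alkyne, (1R,3R)-1-[(2S,3S)-2-{(1E)-2-[(TBS-oxy)methyl]but-1-en-3-yn-1-yl}-4-methylidene-5-oxooxolan-3-yl]-3-methyl-3,4-bis(TES-oxy)butyl (2E)-but-2-enoate F1. The primary silyl ether is oxidised as in step 15 to the corresponding 4-oxo-3-(TES-oxy)butyl ester, the alkyne aldehyde F2. The ring is then closed by a zinc acetylide made by soft deprotonation (Zn(OTf)2, iPr2NEt, toluene, high dilution), so no reducing metal meets the methylene lactone.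

**Step 12.** Facial selectivity may be poor, because the two flanks of the C8 ketone (the ring methine C7 and the C9 methylene next to a quaternary carbon) may not differ enough for the oxazaborolidine, and the intrinsic bias of the C7 centre may oppose it. The exocyclic alkene of 23 may also migrate into conjugation before reduction. The fallback sets out from 23 and comes back at 25. If the bias favours the other face, it is used: reduction with the (R)-catalyst gives the 8S alcohol, (4S,5S)-4-[(1S,3R)-1-hydroxy-3-methyl-3,4-bis(TES-oxy)butyl]-3-methylidene-5-{(1E)-2-[(TBS-oxy)methyl]-4-TMS-but-1-en-3-yn-1-yl}oxolan-2-one F3. This is esterified with inversion by a Mitsunobu reaction with (2E)-but-2-enoic acid (PPh3, DIAD, toluene).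

**Step 9.** The basic dithianyl anion may deprotonate C6 of butenolide 12 (a γ-hydrogen acidified by the enyne), causing racemisation or isomerisation to the γ-alkylidene butenolide instead of conjugate addition. The fallback sets out from 17 and 7 and comes back at 23, forming the C6–C7 bond instead. Lithiated 18 is alkylated with methyl 2-(bromomethyl)prop-2-enoate to the dithiane ester, methyl 2-({2-[(2R)-2-methyl-2,3-bis(TES-oxy)propyl]-1,3-dithian-2-yl}methyl)prop-2-enoate F4. The ketone is unmasked as in step 11 to give methyl (6R)-6-methyl-2-methylidene-4-oxo-6,7-bis(TES-oxy)heptanoate F5. A boron aldol reaction of F5 (Ipc2BOTf, iPr2NEt, CH2Cl2, −78 °C; then 7) through the Z-enol borinate of the C7 methylene gives the syn aldolate, which closes onto the methyl ester to give 23. The Ipc antipode is chosen for Re-face attack on 7.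

**Step 6.** Hydrogenation may go on to the silyl alkyne or the conjugated diene. The fallback sets out from 4 and comes back at 12, so that only one alkyne is present during the hydrogenation. MnO2 gives (2Z)-4-(TBS-oxy)-3-iodobut-2-enal F6. Alkynylation as in step 5 gives methyl (4S,5Z)-7-(TBS-oxy)-4-hydroxy-6-iodohept-5-en-2-ynoate F7. Semihydrogenation and lactonisation as in step 6 give (5R)-5-[(1Z)-3-(TBS-oxy)-2-iodoprop-1-en-1-yl]furan-2(5H)-one F8. A base-free Stille coupling with tributyl[(trimethylsilyl)ethynyl]stannane (Pd2(dba)3, AsPh3, DMF, rt) then gives 12.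

## Further compounds

F1 | step 16 | (1R,3R)-1-[(2S,3S)-2-{(1E)-2-[(TBS-oxy)methyl]but-1-en-3-yn-1-yl}-4-methylidene-5-oxooxolan-3-yl]-3-methyl-3,4-bis(TES-oxy)butyl (2E)-but-2-enoate | C=C1C(=O)O[C@@H](/C=C(/CO[Si](C)(C)C(C)(C)C)C#C)[C@@H]1[C@H](OC(=O)/C=C/C)C[C@@](C)(O[Si](CC)(CC)CC)CO[Si](CC)(CC)CC
F2 | step 16 | (1R,3R)-1-[(2S,3S)-2-{(1E)-2-[(TBS-oxy)methyl]but-1-en-3-yn-1-yl}-4-methylidene-5-oxooxolan-3-yl]-3-methyl-4-oxo-3-(TES-oxy)butyl (2E)-but-2-enoate | C=C1C(=O)O[C@@H](/C=C(/CO[Si](C)(C)C(C)(C)C)C#C)[C@@H]1[C@H](OC(=O)/C=C/C)C[C@@](C)(O[Si](CC)(CC)CC)C=O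
F3 | step 12 | (4S,5S)-4-[(1S,3R)-1-hydroxy-3-methyl-3,4-bis(TES-oxy)butyl]-3-methylidene-5-{(1E)-2-[(TBS-oxy)methyl]-4-TMS-but-1-en-3-yn-1-yl}oxolan-2-one | C=C1C(=O)O[C@@H](/C=C(/CO[Si](C)(C)C(C)(C)C)C#C[Si](C)(C)C)[C@@H]1[C@@H](O)C[C@@](C)(O[Si](CC)(CC)CC)CO[Si](CC)(CC)CC
F4 | step 9 | methyl 2-({2-[(2R)-2-methyl-2,3-bis(TES-oxy)propyl]-1,3-dithian-2-yl}methyl)prop-2-enoate | C=C(CC1(C[C@@](C)(O[Si](CC)(CC)CC)CO[Si](CC)(CC)CC)SCCCS1)C(=O)OC
F5 | step 9 | methyl (6R)-6-methyl-2-methylidene-4-oxo-6,7-bis(TES-oxy)heptanoate | C=C(CC(=O)C[C@@](C)(O[Si](CC)(CC)CC)CO[Si](CC)(CC)CC)C(=O)OC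
F6 | step 6 | (2Z)-4-(TBS-oxy)-3-iodobut-2-enal | O=C/C=C(/CO[Si](C)(C)C(C)(C)C)I
F7 | step 6 | methyl (4S,5Z)-7-(TBS-oxy)-4-hydroxy-6-iodohept-5-en-2-ynoate | COC(=O)C#C[C@@H](O)/C=C(/CO[Si](C)(C)C(C)(C)C)I
F8 | step 6 | (5R)-5-[(1Z)-3-(TBS-oxy)-2-iodoprop-1-en-1-yl]furan-2(5H)-one | O=C1C=C[C@H](/C=C(/CO[Si](C)(C)C(C)(C)C)I)O1
A1 | alternative 1 | furanone butenolide aldehyde (C8 aldehyde, C7=C11 butenolide, 15-O-TBS) | O=C1C=C[C@H](/C=C(/CO[Si](C)(C)C(C)(C)C)C2=CC(=O)[C@@](C)(CC=O)O2)O1
A2 | alternative 1 | furanone-bridged ten-membered lactone with free 8-hydroxyl and C11 methylene group | C1C(=O)O[C@H]2/C=C(/CO[Si](C)(C)C(C)(C)C)C3=CC(=O)[C@@](C)(C[C@@H](O)[C@H]12)O3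
A3 | alternative 2 | (1(10)E)-8-crotonyloxy-3-oxo-15-(TBS-oxy)germacra-1(10),4,11(13)-trien-12,6-olide | C=C1C(=O)O[C@H]2/C=C(/CO[Si](C)(C)C(C)(C)C)C(=O)C/C=C(\C)C[C@@H](OC(=O)/C=C/C)[C@H]12
A4 | alternative 2 | bridged dihydrofuranol with C1 allylic alcohol | C=C1C(=O)O[C@H]2/C=C(/CO[Si](C)(C)C(C)(C)C)C3=C[C@H](O)[C@@](C)(C[C@@H](OC(=O)/C=C/C)[C@H]12)O3
A5 | alternative 3 | iodoalkene lactone with tertiary propargylic alcohol (8-O-TES, 15-O-TBS, no methylene) | C1C(=O)O[C@@H](/C=C(/CO[Si](C)(C)C(C)(C)C)I)[C@@H]1[C@H](O[Si](CC)(CC)CC)C[C@@](C)(O)C#C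
A6 | alternative 3 | furanone-bridged ten-membered lactone lacking methylene and crotonate (8-O-TES) | C1C(=O)O[C@H]2/C=C(/CO[Si](C)(C)C(C)(C)C)C3=CC(=O)[C@@](C)(C[C@@H](O[Si](CC)(CC)CC)[C@H]12)O3
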